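**Retrosynthetic overview**

1. The oxirane comes last by Sharpless epoxidation of the (E)-allylic alcohol, which comes from carboalumination and hydroxymethylation of a terminal alkyne (C-13 to C-16).
2. The halim-1(10)-ene core comes from a reductive 1,2-methyl shift (C-10 to C-9) in a cis-fused 10-methyl-1,8-diene; the shift is pulled to the C-10/C-1/C-2 allyl cation and ended by hydride at C-2.
3. The diene comes from Negishi coupling of a C-9 enol triflate; the bicyclic ketone comes from closing ring A onto ring B by palladium-catalysed enolate alkenylation (C-10 to C-1).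
4. The C-4 quaternary centre comes from an ester enolate alkylation under 1,2-induction from C-5; C-5 comes from a catalytic asymmetric Mukaiyama–Michael addition to cyclohex-2-enone.
5. Ring order: ring B is bought, ring A is closed in step 4, the oxirane in step 9.

Atom labels C-1 to C-16 follow halimane numbering of the target (C-4 carries the ester, C-10 is the sp2 ring-fusion carbon, C-9 carries the side chain).

Assumption: the (R)-oxazaborolidinium catalyst of step 2 gives the (R)-configured ring carbon; if the sense of induction is the reverse, its (S)-enantiomer is used.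

**Step 1**
Reactants: 1 methyl propanoate
Product: 2 (E)-1-methoxy-1-(trimethylsilyloxy)prop-1-ene
Conditions: LDA, THF, −78 °C; Me3SiCl, −78 °C → rt; distil
Reagents that add atoms: chlorotrimethylsilane, C[Si](C)(C)Cl
Why: Kinetic ester deprotonation and O-silylation of the lithium enolate (standard ketene silyl acetal synthesis) give the Mukaiyama donor, whose double-bond geometry does not matter because this carbon is re-enolised in step 3.

**Step 2**
Reactants: 2 (E)-1-methoxy-1-(trimethylsilyloxy)prop-1-ene; 3 cyclohex-2-en-1-one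
Product: 5 methyl 2-[(1R)-2-methyl-3-oxocyclohexyl]propanoate, via silyl enol ether 4 (not isolated)
Conditions: (R)-1-(2-methylphenyl)-3,3-diphenyltetrahydro-1H,3H-pyrrolo[1,2-c][1,3,2]oxazaborole (10 mol %), HN(SO2CF3)2 (10 mol %), Ph3PO (20 mol %), toluene, −20 °C; then BnMe3NF, MeI, THF, 0 °C → rt
Reagents that add atoms: iodomethane, CI
Why: Chiral oxazaborolidinium-catalysed Mukaiyama–Michael addition of a ketene silyl acetal to a cyclic enone sets the ring stereocentre (later C-5) as R by attack on the enone face left open by the catalyst, and the silyl enol ether formed by silyl transfer is then methylated regiospecifically at the ring carbon between C-5 and the carbonyl (later C-10) by fluoride-mediated enolate alkylation.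

**Step 3**
Reactants: 5 methyl 2-[(1R)-2-methyl-3-oxocyclohexyl]propanoate; 6 (Z)-1,3-dichloroprop-1-ene
Product: 9 methyl (2S,4Z)-5-chloro-2-methyl-2-[(1R)-2-methyl-3-oxocyclohexyl]pent-4-enoate, via kinetic silyl enol ether 7 (not isolated), via alkylated silyl enol ether 8 (not isolated)
Conditions: LDA (1.05 equiv), THF, −78 °C; Me3SiCl (1.05 equiv); LDA (1.15 equiv), DMPU, −78 °C; 6, −78 → −20 °C; 1 M HCl
Reagents that add atoms: chlorotrimethylsilane, C[Si](C)(C)Cl (its silyl group stays only in 7 and 8)
Why: With the ketone masked in situ as its kinetic silyl enol ether the ester α-hydrogen is the only acidic site, and the ester enolate is alkylated by the allylic chloride under A(1,3)-strain control (H-5 in the enolate plane, electrophile anti to the branched ring carbon C-10), which sets the quaternary centre (later C-4) as S by acyclic 1,2-induction in an enolate alkylation.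

**Step 4**
Reactants: 9 methyl (2S,4Z)-5-chloro-2-methyl-2-[(1R)-2-methyl-3-oxocyclohexyl]pent-4-enoate
Product: 10 methyl (1S,4aR,8aR)-1,4a-dimethyl-5-oxo-1,2,4a,5,6,7,8,8a-octahydronaphthalene-1-carboxylate
Conditions: Pd(OAc)2 (5 mol %), P(t-Bu)3·HBF4 (10 mol %), NaOt-Bu, toluene, 60 °C
Reagents that add atoms: none
Why: Palladium-catalysed intramolecular α-alkenylation of the ketone enolate (Buchwald–Hartwig-type enolate coupling with retention of the Z alkene) closes ring A, because only the more substituted enolate can reach the alkenylpalladium centre through a six-membered ring, and axial C–C bond formation next to the equatorial C-5 side chain sets quaternary C-10 with its methyl cis to H-5 (cis ring fusion).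

**Step 5**
Reactants: 10 methyl (1S,4aR,8aR)-1,4a-dimethyl-5-oxo-1,2,4a,5,6,7,8,8a-octahydronaphthalene-1-carboxylate
Product: 12 methyl (1S,4aR,8aR)-1,4a,6-trimethyl-5-[(trifluoromethanesulfonyl)oxy]-1,2,4a,7,8,8a-hexahydronaphthalene-1-carboxylate, via 6-methyl ketone 11 (not isolated)
Conditions: LDA, THF, −78 °C; MeI, −78 → 0 °C; KHMDS, −78 °C; PhNTf2, −78 → 0 °C
Reagents that add atoms: iodomethane, CI; N-phenylbis(trifluoromethanesulfonimide), O=S(=O)(N(c1ccccc1)S(=O)(=O)C(F)(F)F)C(F)(F)F
Why: C-8 is the only enolisable position, so enolate methylation followed by KHMDS/PhNTf2 O-triflation of the tetrasubstituted enolate gives one enol triflate regioisomer, and the C-8 configuration of 11 is lost as intended.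

**Step 6**
Reactants: 12 methyl (1S,4aR,8aR)-1,4a,6-trimethyl-5-[(trifluoromethanesulfonyl)oxy]-1,2,4a,7,8,8a-hexahydronaphthalene-1-carboxylate; 13 4-bromobut-1-yne
Product: 15 methyl (1S,4aR,8aR)-5-(but-3-yn-1-yl)-1,4a,6-trimethyl-1,2,4a,7,8,8a-hexahydronaphthalene-1-carboxylate, via but-3-yn-1-ylzinc bromide 14 (not isolated)
Conditions: 13, Zn dust, LiCl, THF, 40 °C; then 12, Pd(OAc)2 (5 mol %), SPhos (10 mol %), THF/NMP, 50 °C
Reagents that add atoms: zinc, [Zn] (stays only in 14)
Why: Zinc insertion into the primary bromide gives an alkylzinc bromide that tolerates the terminal alkyne, and palladium-catalysed Negishi sp2–sp3 coupling with the enol triflate attaches C-11 to C-14 without touching a stereocentre.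

**Step 7**
Reactants: 15 methyl (1S,4aR,8aR)-5-(but-3-yn-1-yl)-1,4a,6-trimethyl-1,2,4a,7,8,8a-hexahydronaphthalene-1-carboxylate
Product: 16 methyl (1S,5S,6R,8aR)-5-(but-3-yn-1-yl)-1,5,6-trimethyl-1,2,3,5,6,7,8,8a-octahydronaphthalene-1-carboxylate
Conditions: CF3CO2H (5 equiv), Et3SiH (3 equiv), CH2Cl2, −20 → 0 °C; Et3N quench
Reagents that add atoms: none
Why: Proposed new method: an ionic hydrogenation interrupted by a skeletal shift – CF3CO2H protonates the tetrasubstituted C-8=C-9 bond on the face anti to the pseudoaxial C-10 methyl, this methyl migrates suprafacially to the C-9 cation (Wagner–Meerwein 1,2-shift) because the shift turns a tertiary cation into the C-10/C-1/C-2 allyl cation, and Et3SiH then gives hydride to the unhindered secondary terminus C-2, which leaves the C-1=C-10 bond, sets C-8 (H anti to the migrated methyl) and quaternary C-9 (methyl on the face of H-5) and keeps H-5 because C-10 is never a long-lived non-conjugated cation; the closest known reactions are CF3CO2H/Et3SiH ionic hydrogenation of alkenes and Lewis-acid induced 1,2-hydride/1,2-methyl backbone shifts of labdane-type cations.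

**Step 8**
Reactants: 16 methyl (1S,5S,6R,8aR)-5-(but-3-yn-1-yl)-1,5,6-trimethyl-1,2,3,5,6,7,8,8a-octahydronaphthalene-1-carboxylate
Product: 19 methyl (1S,5S,6R,8aR)-5-[(3E)-5-hydroxy-3-methylpent-3-en-1-yl]-1,5,6-trimethyl-1,2,3,5,6,7,8,8a-octahydronaphthalene-1-carboxylate, via alkenylalane 17 (not isolated), via lithium alanate 18 (not isolated)
Conditions: Me3Al, Cp2ZrCl2 (0.3 equiv), CH2Cl2, 0 °C → rt; evaporate; n-BuLi, THF, −78 °C; (CH2O)n, −78 °C → rt; aq. Rochelle salt
Reagents that add atoms: trimethylaluminium, C[Al](C)C; formaldehyde (as paraformaldehyde), C=O; n-butyllithium, [Li]CCCC (its butyl group and lithium stay only in 18)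
Why: Zirconium-catalysed Negishi carboalumination adds methyl and aluminium syn to the terminal alkyne with methyl on the internal carbon, and hydroxymethylation of the alanate with formaldehyde goes with retention, so the trisubstituted alkene is formed as the E isomer.

**Step 9**
Reactants: 19 methyl (1S,5S,6R,8aR)-5-[(3E)-5-hydroxy-3-methylpent-3-en-1-yl]-1,5,6-trimethyl-1,2,3,5,6,7,8,8a-octahydronaphthalene-1-carboxylate
Product: 20 methyl (1S,5S,6R,8aR)-5-{2-[(2R,3R)-3-(hydroxymethyl)-2-methyloxiran-2-yl]ethyl}-1,5,6-trimethyl-1,2,3,5,6,7,8,8a-octahydronaphthalene-1-carboxylate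
Conditions: Ti(Oi-Pr)4 (10 mol %), D-(−)-diethyl tartrate (12 mol %), t-BuOOH, 4 Å MS, CH2Cl2, −20 °C
Reagents that add atoms: tert-butyl hydroperoxide, CC(C)(C)OO
Why: Sharpless asymmetric epoxidation, in which the titanium D-(−)-tartrate catalyst delivers oxygen to the (E)-allylic alcohol under reagent control to give the (2R,3R)-type epoxy alcohol, i.e. 13R,14R, while the isolated trisubstituted ring alkene is not touched.

**Compound list**

1 | methyl propanoate | CCC(=O)OC | starting material
2 | (E)-1-methoxy-1-(trimethylsilyloxy)prop-1-ene | C/C=C(OC)/O[Si](C)(C)C | intermediate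
3 | cyclohex-2-en-1-one | O=C1C=CCCC1 | starting material
4 | methyl 2-[(1R)-3-(trimethylsilyloxy)cyclohex-2-en-1-yl]propanoate (both epimers at the propanoate carbon) | COC(=O)C(C)[C@@H]1CCCC(O[Si](C)(C)C)=C1 | intermediate
5 | methyl 2-[(1R)-2-methyl-3-oxocyclohexyl]propanoate (epimers at the propanoate carbon and at ring C-2) | COC(=O)C(C)[C@@H]1CCCC(=O)C1C | intermediate
6 | (Z)-1,3-dichloroprop-1-ene | ClC/C=C\Cl | starting material
7 | methyl 2-[(1R)-2-methyl-3-(trimethylsilyloxy)cyclohex-3-en-1-yl]propanoate | COC(=O)C(C)[C@@H]1CCC=C(O[Si](C)(C)C)C1C | intermediate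
8 | methyl (2S,4Z)-5-chloro-2-methyl-2-[(1R)-2-methyl-3-(trimethylsilyloxy)cyclohex-3-en-1-yl]pent-4-enoate | COC(=O)[C@@](C)(C/C=C\Cl)[C@@H]1CCC=C(O[Si](C)(C)C)C1C | intermediate
9 | methyl (2S,4Z)-5-chloro-2-methyl-2-[(1R)-2-methyl-3-oxocyclohexyl]pent-4-enoate | COC(=O)[C@@](C)(C/C=C\Cl)[C@@H]1CCCC(=O)C1C | intermediate
10 | methyl (1S,4aR,8aR)-1,4a-dimethyl-5-oxo-1,2,4a,5,6,7,8,8a-octahydronaphthalene-1-carboxylate (cis-fused; angular methyl and ring-fusion H on one face, ester on the other) | COC(=O)[C@@]1(C)CC=C[C@]2(C)[C@H]1CCCC2=O | intermediate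
11 | methyl (1S,4aR,8aR)-1,4a,6-trimethyl-5-oxo-1,2,4a,5,6,7,8,8a-octahydronaphthalene-1-carboxylate (C-6 epimers) | COC(=O)[C@@]1(C)CC=C[C@]2(C)[C@H]1CCC(C)C2=O | intermediate
12 | methyl (1S,4aR,8aR)-1,4a,6-trimethyl-5-[(trifluoromethanesulfonyl)oxy]-1,2,4a,7,8,8a-hexahydronaphthalene-1-carboxylate | COC(=O)[C@@]1(C)CC=C[C@]2(C)[C@H]1CCC(C)=C2OS(=O)(=O)C(F)(F)F | intermediate
13 | 4-bromobut-1-yne | BrCCC#C | starting material
14 | but-3-yn-1-ylzinc bromide | Br[Zn]CCC#C | intermediate
15 | methyl (1S,4aR,8aR)-5-(but-3-yn-1-yl)-1,4a,6-trimethyl-1,2,4a,7,8,8a-hexahydronaphthalene-1-carboxylate | COC(=O)[C@@]1(C)CC=C[C@]2(C)[C@H]1CCC(C)=C2CCC#C | intermediate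
16 | methyl (1S,5S,6R,8aR)-5-(but-3-yn-1-yl)-1,5,6-trimethyl-1,2,3,5,6,7,8,8a-octahydronaphthalene-1-carboxylate | COC(=O)[C@@]1(C)CCC=C2[C@H]1CC[C@@H](C)[C@]2(C)CCC#C | intermediate
17 | dimethyl[(E)-alkenyl]alane from syn methylalumination of 16 (Al on the terminal carbon, cis to the new methyl) | COC(=O)[C@@]1(C)CCC=C2[C@H]1CC[C@@H](C)[C@]2(C)CC/C(C)=C/[Al](C)C | intermediate
18 | lithium butyl(dimethyl)[(E)-alkenyl]alanate from 17 | COC(=O)[C@@]1(C)CCC=C2[C@H]1CC[C@@H](C)[C@]2(C)CC/C(C)=C/[Al-](C)(C)CCCC.[Li+] | intermediate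
19 | methyl (1S,5S,6R,8aR)-5-[(3E)-5-hydroxy-3-methylpent-3-en-1-yl]-1,5,6-trimethyl-1,2,3,5,6,7,8,8a-octahydronaphthalene-1-carboxylate | COC(=O)[C@@]1(C)CCC=C2[C@H]1CC[C@@H](C)[C@]2(C)CC/C(C)=C/CO | intermediate
20 | methyl (1S,5S,6R,8aR)-5-{2-[(2R,3R)-3-(hydroxymethyl)-2-methyloxiran-2-yl]ethyl}-1,5,6-trimethyl-1,2,3,5,6,7,8,8a-octahydronaphthalene-1-carboxylate | COC(=O)[C@@]1(C)CCC=C2[C@H]1CC[C@@H](C)[C@]2(C)CC[C@@]1(C)O[C@@H]1CO | target

**Step count**

Total: 9 steps. Longest linear sequence: 9 steps (1 to 20); the route is linear and all other inputs are commercial.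

**Three steps most likely to fail**

Step 7 (the proposed new step). The risks are plain reduction of the C-8=C-9 bond without the shift, protonation from the methyl face (C-8 epimer), and acid-induced drift of the new alkene to C-5=C-10. The fallback uses known chemistry and separates cation capture from reduction. It sets out from 15. Dry HCl in CH2Cl2 at −78 °C brings about the classical hydrochlorination with Wagner–Meerwein methyl shift (pinene to bornyl chloride type), and chloride captures the allyl cation at C-2 to give methyl (1S,5S,6R,8aR)-5-(but-3-yn-1-yl)-3-chloro-1,5,6-trimethyl-1,2,3,5,6,7,8,8a-octahydronaphthalene-1-carboxylate F1. NaBH4 in DMSO then replaces the allylic chloride by hydride, and the sequence comes back to the route at 16.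

Step 3. The facial selectivity at C-4 rests on a modest size difference between the two ring carbons on C-5, so the selectivity may be low or inverted. The fallback reverses the order in which the two C-4 substituents are put on, so the group that arrives last changes. It sets out from 3. Methyl acetate (commercial) is alkylated with 6 (LDA, THF, −78 °C) to methyl (4Z)-5-chloropent-4-enoate F2, which is converted as in step 1 into (4Z)-5-chloro-1-methoxy-1-(trimethylsilyloxy)penta-1,4-diene F3. The Michael addition and methylation of step 2 then give methyl (4Z)-5-chloro-2-[(1R)-3-(trimethylsilyloxy)cyclohex-2-en-1-yl]pent-4-enoate F4 and from it methyl (4Z)-5-chloro-2-[(1R)-2-methyl-3-oxocyclohexyl]pent-4-enoate F5. In situ silylation as in step 3 gives methyl (4Z)-5-chloro-2-[(1R)-2-methyl-3-(trimethylsilyloxy)cyclohex-3-en-1-yl]pent-4-enoate F6. LDA and then MeI bring in the C-4 methyl last, and the sequence comes back to the route at 8.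

Step 4. The risks are slow oxidative addition of the alkenyl chloride, base-induced loss of HCl to an alkyne, and a slow reductive elimination that makes the crowded quaternary C-10. The fallback replaces the cross-coupling by an endo-selective carbocyclisation of an alkyne. It sets out from 5. Silylation as in step 3 (via 7), LDA and 3-bromoprop-1-yne give methyl (2S)-2-methyl-2-[(1R)-2-methyl-3-(trimethylsilyloxy)cyclohex-3-en-1-yl]pent-4-ynoate F7, and acidic work-up gives methyl (2S)-2-methyl-2-[(1R)-2-methyl-3-oxocyclohexyl]pent-4-ynoate F8. Me3SiCl, NaI and Et3N in MeCN give the more substituted silyl enol ether methyl (2S)-2-methyl-2-[(1R)-2-methyl-3-(trimethylsilyloxy)cyclohex-2-en-1-yl]pent-4-ynoate F9. W(CO)6 under irradiation in THF with water (tungsten vinylidene, attack of the enol ether on the terminal alkyne carbon, six-membered endo closure) then gives the ring A alkene, and the sequence comes back to the route at 10.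

**Further compounds**

F1 | step 7 | methyl (1S,5S,6R,8aR)-5-(but-3-yn-1-yl)-3-chloro-1,5,6-trimethyl-1,2,3,5,6,7,8,8a-octahydronaphthalene-1-carboxylate (C-3 epimers) | COC(=O)[C@@]1(C)CC(Cl)C=C2[C@H]1CC[C@@H](C)[C@]2(C)CCC#C
F2 | step 3 | methyl (4Z)-5-chloropent-4-enoate | COC(=O)CC/C=C\Cl
F3 | step 3 | (4Z)-5-chloro-1-methoxy-1-(trimethylsilyloxy)penta-1,4-diene | COC(O[Si](C)(C)C)=CC/C=C\Cl
F4 | step 3 | methyl (4Z)-5-chloro-2-[(1R)-3-(trimethylsilyloxy)cyclohex-2-en-1-yl]pent-4-enoate | COC(=O)C(C/C=C\Cl)[C@@H]1CCCC(O[Si](C)(C)C)=C1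
F5 | step 3 | methyl (4Z)-5-chloro-2-[(1R)-2-methyl-3-oxocyclohexyl]pent-4-enoate | COC(=O)C(C/C=C\Cl)[C@@H]1CCCC(=O)C1C
F6 | step 3 | methyl (4Z)-5-chloro-2-[(1R)-2-methyl-3-(trimethylsilyloxy)cyclohex-3-en-1-yl]pent-4-enoate | COC(=O)C(C/C=C\Cl)[C@@H]1CCC=C(O[Si](C)(C)C)C1C
F7 | step 4 | methyl (2S)-2-methyl-2-[(1R)-2-methyl-3-(trimethylsilyloxy)cyclohex-3-en-1-yl]pent-4-ynoate | COC(=O)[C@@](C)(CC#C)[C@@H]1CCC=C(O[Si](C)(C)C)C1C
F8 | step 4 | methyl (2S)-2-methyl-2-[(1R)-2-methyl-3-oxocyclohexyl]pent-4-ynoate | COC(=O)[C@@](C)(CC#C)[C@@H]1CCCC(=O)C1C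
F9 | step 4 | methyl (2S)-2-methyl-2-[(1R)-2-methyl-3-(trimethylsilyloxy)cyclohex-2-en-1-yl]pent-4-ynoate | COC(=O)[C@@](C)(CC#C)[C@@H]1CCCC(O[Si](C)(C)C)=C1C
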